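Sunday's flask at 80 °C and Tuesday's at 75 °C have the same charge, and the readings at 5.00 h put Sunday's use of substrate at 41.7% against Tuesday's 37.4%, yet its target reads just 2.1 percentage points ahead. Sunday's flask is the one we are asked about, and it is followed further below.

| setting | Sunday's | Tuesday's | flask |
|---|---|---|---|
| substrate | 0.15 M | 0.15 M | 0.15 M |
| reagent | 0.165 M | 0.165 M | 0.165 M |
| catalyst | 3 mM | 3 mM | 3.0 mM |
| temperature | 80 °C | 75 °C | 80 °C |
| remark | the very flask that is asked about, followed so far | run made earlier |  |
| time |  |  | 8.0 h |

- Sunday's (time / h: target / %, substrate / %): 0.417: 4.9, 94.4; 0.667: 7.8, 90.0; 1.00: 12.4, 86.2; 2.00: 17.0, 76.9; 3.00: 21.8, 67.3; 5.00: 26.5, 58.3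
- Tuesday's (time / h: target / %, substrate / %): 0.417: 5.2, 96.1; 0.667: 6.8, 94.0; 1.00: 9.3, 91.5; 2.00: 16.0, 81.3; 3.00: 21.4, 76.0; 5.00: 24.4, 62.6

(readings scatter by 1 percentage point)

- dusk: at 8.0 h add reagent, 50.0% of the amount charged, then wait 8.0 h
- summer: change nothing and wait 8.0 h more
- winter: at 8.0 h take out 90% of the target then present, then wait 8.0 h
- dawn: at 8.0 h add catalyst, 100% of the amount charged, then wait 8.0 h
- spring: at 8.0 h raise the temperature by 10 K, then wait 8.0 h

- removed target is counted in
- what was read earlier has a scatter of 1 percentage point, one standard deviation
- additions bring no volume worth counting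

- target, in percent of the substrate first charged, at 8.0 h
- what to do for the largest gain in target; "none" if nothing gains more than 2 percentage points (dusk / summer / winter / dawn / spring / none)
- target present, with what was taken out counted in, in percent of the substrate first charged, after dawn
- target present, with what was taken out counted in, in percent of the substrate first charged, after spring

We follow one substrate molecule through two forks: it is used and becomes target, and then it stays target or leaves for something we do not read. The kept share, or selectivity to target, is target over substrate used. In Sunday's flask it reads 89.9% at 1.00 h and 63.5% at 5.00 h; Tuesday's last share reads 65.2%. These last shares differ by 1.7 points, and with a scatter of 1 point on each reading we cannot tell them apart; that does not show that the two flasks keep alike.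

If use runs steadily, which is rough, and each target molecule has a steady chance of leaving, the kept share is one minus exp(−x), over x, with x the time divided by the lifetime of target, the mean stay of a target molecule before it leaves, read here as 5.00 h. We chose that lifetime to match the reading, so this is no check: it gives 63.2% at 5.00 h, against the 63.5% read.

Reagent is charged at 1.10 times the substrate, so we let inverse substrate grow in step with time. Sunday's flask then has 46.6% substrate at 8.0 h, keeps 49.9% of what it used, and holds 26.6% target. Over 8.0 h more, a target molecule left in the flask survives with chance 20.2%. Waiting therefore ends near 13.5%, while taking out 90% of the target ends near 32.6%. We choose winter; the runs hold catalyst fixed, so they do not show what dawn does to the lifetime.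

The forecast gives 25%, winter, 17% after dawn and 9% after spring, and says “Winter is the only gain”.

Sunday's flask gives 25.8% at 8.0 h, against our 26.6%; the best option is winter, gaining 8.1 points, while dawn ends at 9.88% and spring at 12.8%.

    target + catalyst ⇌ isomer of the product + catalyst, rate k1*[catalyst]*[target] forward; the back reaction follows from the equilibrium constant (k = 44.0 M⁻¹ h⁻¹, Ea = 61.0 kJ mol⁻¹)
    substrate + reagent ⇌ isomer of the product (K = 640 M⁻¹, k = 0.0370 M⁻¹ h⁻¹, Ea = 84.0 kJ mol⁻¹, ΔH = −66.0 kJ mol⁻¹)
    substrate + reagent ⇌ target (K = 16.0 M⁻¹, k = 0.900 M⁻¹ h⁻¹, Ea = 65.0 kJ mol⁻¹, ΔH = −9.00 kJ mol⁻¹)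
    (constants at 80 °C)

In this scheme the step out of target runs in proportion to catalyst, so for the neighbour flask with 1.80 mM of catalyst we stretch the lifetime to 8.33 h, which gives a kept share of 64.3%; that flask stands at 64.1%. Sunday's flask keeps 50.7% at 8.0 h against our 49.9%, and it is not at rest: target is made at 0.749 of the rate at which it is used up, and the slowest mode has a half-life of 8.64 h. At 80.0 h substrate has fallen to 10.0%, the isomer of the product holds 86.9%, and target is down to 3.10%.

The runs stem from a simulated flask from invented constants, noise included.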